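Ring B is disconnected at C1'–C6'. C1', the ether carbon, lies between the hydroxyl carbons C2' and C6'. It can therefore begin as the OCH2 carbon on C6 of a 4-methoxy-5-methyl-2-pyrone, whose methoxy group becomes the C4' ether and whose C5 methyl becomes the C3' methyl. In one operation methoxide opens the lactone and the carbanion next to the aryloxy oxygen closes ring B on the released ester, giving the hindered diaryl ether as a resorcinol. The precursor is the ring A aryloxymethyl pyrone. Its ring A acetyl is carried as a 1-ethoxyethenyl group and its C3 hydroxyl as a methyl ether, because a free ortho acetyl would trap the same carbanion as a benzofuran.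

Key step: step 9

Remarks on the chemistry
- Numbering. Ring A: C1 O-aryl, C2 acetyl, C3 OH, C4 Me, C5 OMe, C6 H. Ring B: C1' O-aryl, C2' OH, C3' Me, C4' OMe, C5' acetyl, C6' OH.
- In the ring-opened ester the ester carbon and C4 are cis on C2=C3. CO2Me and OMe rank highest and lie on opposite sides, so this is the (2E)-3-methoxy-4-methyl-5-oxohex-2-enoate.
- Both carbons of the reacting enolate (chain C5 and C6) become ring atoms, so the closure is 6-(enolendo)-exo-trig.
- An ortho-acetylaryloxymethyl ketone under base closes by a 5-(enolexo)-exo-trig aldol and dehydrates to a 2-acyl-3-methylbenzofuran. An ortho acetyl also activates ring A for a Smiles shift to a neighbouring phenoxide. The ketone is therefore masked during the basic step, and everything after its release is run under acid.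
- A symmetric ring A phenol with a single OH removes any choice of oxygen in the ether-forming step. The C3 hydroxyl is released later by chelation control.
- Assumption: 3,5-dimethoxy-4-methylphenol is not taken as a stock chemical and is made from 2,6-dimethoxytoluene.

Step 1
Reactants: 1 methyl 3-oxopentanoate; 2 N-methoxy-N-methylacetamide
Product: 3 methyl 4-methyl-3,5-dioxohexanoate (racemic at C4)
Conditions: LiN(iPr)2 (2.2 equiv), THF, −78 to 0 °C; 2, −78 °C to rt; aq. HCl
Reagents that add atoms: none
Why: γ-Acylation of a β-keto ester dianion (crossed Claisen condensation): only the more basic C4 carbanion reacts, and the N-methoxy-N-methylamide holds the chelated tetrahedral adduct until the quench, so over-addition and proton transfer do not interfere; the labile C4 centre vanishes in step 2.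

Step 2
Reactants: 3 methyl 4-methyl-3,5-dioxohexanoate
Product: 4 4-hydroxy-5,6-dimethyl-2H-pyran-2-one
Conditions: DBU (1.0 equiv), toluene, reflux; 1 M HCl
Reagents that add atoms: none
Why: Base-induced enol lactonisation of a 3,5-dioxo ester: the C5 enolate oxygen attacks the ester (6-exo-trig), methanol leaves, and the conjugated 4-hydroxy-2-pyrone is the thermodynamic sink.

Step 3
Reactants: 4 4-hydroxy-5,6-dimethyl-2H-pyran-2-one
Product: 5 4-methoxy-5,6-dimethyl-2H-pyran-2-one
Conditions: Me2SO4 (1.2 equiv), K2CO3, acetone, reflux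
Reagents that add atoms: dimethyl sulfate, COS(=O)(=O)OC
Why: O-Alkylation of a vinylogous carboxylic acid (Williamson type): with K2CO3 in acetone the hard sulfate ester methylates the C4 oxygen and should give the 4-methoxy-2-pyrone rather than the 2-methoxy-4-pyrone isomer.

Step 4
Reactants: 5 4-methoxy-5,6-dimethyl-2H-pyran-2-one
Product: 6 6-(bromomethyl)-4-methoxy-5-methyl-2H-pyran-2-one
Conditions: NBS (1.05 equiv), AIBN (5 mol %), PhCF3, reflux
Reagents that add atoms: N-bromosuccinimide, O=C1CCC(=O)N1Br
Why: Wohl–Ziegler bromination: the radical at the C6 methyl is delocalised through C5 and C3 to the lactone carbonyl whereas that at the C5 methyl is only cross-conjugated, the non-polar radical medium holds back ionic bromination at C3, and this is the usual entry to 6-(halomethyl)-4-methoxy-2-pyrones.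

Step 5
Reactants: 7 2,6-dimethoxytoluene
Product: 9 3,5-dimethoxy-4-methylphenol, via aryl pinacol boronate 8 (not isolated)
Conditions: [Ir(OMe)(cod)]2 (1.5 mol %), 4,4'-di-tert-butyl-2,2'-bipyridine (3 mol %), B2pin2 (0.6 equiv), THF, 80 °C; then aq. NaOH, 30% H2O2, 0 °C to rt; HCl
Reagents that add atoms: bis(pinacolato)diboron, CC1(C)OB(OC1(C)C)B1OC(C)(C)C(C)(C)O1 (boryl group of 8 only); hydrogen peroxide, OO
Why: Sterically controlled iridium-catalysed aromatic C–H borylation followed by oxidation of the C–B bond: the position para to the methyl group is the only C–H without an ortho substituent, and the oxidation puts the hydroxyl exactly there.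

Step 6
Reactants: 9 3,5-dimethoxy-4-methylphenol
Product: 11 tert-butyl(2-iodo-3,5-dimethoxy-4-methylphenoxy)dimethylsilane, via iodophenol 10 (not isolated)
Conditions: NIS (1.0 equiv), DMF, 0 °C, dark; then imidazole, TBSCl, rt
Reagents that add atoms: N-iodosuccinimide, O=C1CCC(=O)N1I; tert-butyldimethylsilyl chloride, CC(C)(C)[Si](C)(C)Cl
Why: Electrophilic aromatic iodination followed by silylation: the para position is blocked by the methyl group and the two ortho positions are equivalent, so one equivalent of NIS can give only one mono-iodide, and the silyl ether covers the phenol for the coupling.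

Step 7
Reactants: 11 tert-butyl(2-iodo-3,5-dimethoxy-4-methylphenoxy)dimethylsilane; 12 tributyl(1-ethoxyethenyl)stannane
Product: 13 tert-butyl[2-(1-ethoxyethenyl)-3,5-dimethoxy-4-methylphenoxy]dimethylsilane
Conditions: Pd(PPh3)4 (5 mol %), CuI (10 mol %), 1,4-dioxane, 100 °C; K2CO3-doped silica
Reagents that add atoms: none
Why: Stille coupling with an α-stannyl enol ether, the standard delivery of a latent acetyl group: zerovalent palladium inserts into the aryl iodide, CuI speeds transmetalation at the crowded centre, and the coupling is run before the pyrone is attached so that the arylpalladium species has no tethered alkene for a Heck cyclisation.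

Step 8
Reactants: 13 tert-butyl[2-(1-ethoxyethenyl)-3,5-dimethoxy-4-methylphenoxy]dimethylsilane; 6 6-(bromomethyl)-4-methoxy-5-methyl-2H-pyran-2-one
Product: 15 6-{[2-(1-ethoxyethenyl)-3,5-dimethoxy-4-methylphenoxy]methyl}-4-methoxy-5-methyl-2H-pyran-2-one, via caesium phenolate 14 (not isolated)
Conditions: CsF (2.5 equiv), dry DMF, 0 °C to rt
Reagents that add atoms: caesium fluoride, [F-].[Cs+] (caesium ion of 14 only)
Why: Fluoride-triggered Williamson ether synthesis: desilylation frees the only phenoxide in a dry basic medium that spares the enol ether, and the crowded C–O bond is made by SN2 at a primary, allylic-type bromide rather than at an aromatic carbon.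

Step 9
Reactants: 15 6-{[2-(1-ethoxyethenyl)-3,5-dimethoxy-4-methylphenoxy]methyl}-4-methoxy-5-methyl-2H-pyran-2-one
Product: 18 1-[6-(2,6-dihydroxy-4-methoxy-3-methylphenoxy)-2,4-dimethoxy-3-methylphenyl]ethanone, via ring-opened (2E)-keto enoate 16 (not isolated), via enol ether resorcinol 17 (not isolated)
Conditions: Mg(OMe)2 (5 equiv), MeOH, reflux, argon; then 1 M HCl, THF, 0 °C to rt
Reagents that add atoms: water, O; magnesium methoxide, C[O-].C[O-].[Mg+2] (ester methoxy group of 16 only)
Why: Proposed new method: methoxide adds to the lactone carbonyl (pyrone C2) and the ring opens to the magnesium enolate of 16, whose ester and keto chain stay cis on the enol ether double bond (the 2E isomer, also the more stable one); reversible proton transfer from the stabilised C4 anion to the OCH2 position gives the α-aryloxy enolate, its carbon attacks the ester carbonyl, methoxide leaves, and the cyclohexenedione tautomer enolises irreversibly to resorcinol 17, which sets the C1'–C6' bond. The closest known reactions are the Mg(OMe)2 methanolysis of 4-methoxy-2-pyrones to 3-methoxy-5-oxo enoates and the Claisen (Dieckmann-type) cyclisation of 5-oxo and 3,5-dioxo esters to cyclohexane-1,3-diones, resorcinols and phloroglucinols; new is their union in one flask with a carbanion activated only by one ketone and an aryloxy group. Ring B closes in the 6-(enolendo)-exo-trig mode, since both enolate carbons (chain C5 and C6) become ring atoms. No stereocentre is formed, and the labile C4 centre of 16 disappears on aromatisation. The step needs chemoselectivity of the carbanion for the ester, and 15 secures it because ring A holds no carbonyl group and no acidic proton: the 1-ethoxyethenyl group is inert to alkoxide, so neither the 5-(enolexo)-exo-trig aldol to a benzofuran nor a Smiles shift of ring A can compete, and enolisation at C4 is reversible and leads nowhere. The acid quench then hydrolyses the enol ether of 17 to the acetyl group of 18.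

Step 10
Reactants: 18 1-[6-(2,6-dihydroxy-4-methoxy-3-methylphenoxy)-2,4-dimethoxy-3-methylphenyl]ethanone
Product: 19 1-[6-(2,6-dihydroxy-4-methoxy-3-methylphenoxy)-2-hydroxy-4-methoxy-3-methylphenyl]ethanone
Conditions: BCl3 (4 equiv), CH2Cl2, −78 to 0 °C; H2O
Reagents that add atoms: none
Why: Chelation-controlled Lewis acid cleavage of an aryl methyl ether: boron bound to the acetyl oxygen reaches only the ortho methoxy group at C3 of ring A, and since ring B carries no carbonyl group at this stage its C4' methoxy group and the C5 methoxy group of ring A have no such assistance and should stay.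

Step 11
Reactants: 19 1-[6-(2,6-dihydroxy-4-methoxy-3-methylphenoxy)-2-hydroxy-4-methoxy-3-methylphenyl]ethanone
Product: 20 leprolomin, 1-[3-(2-acetyl-3-hydroxy-5-methoxy-4-methylphenoxy)-2,4-dihydroxy-6-methoxy-5-methylphenyl]ethanone
Conditions: AcOH (5 equiv), BF3·OEt2 (excess), 80 °C; then H2O–MeOH, 60 °C
Reagents that add atoms: acetic acid, CC(=O)O
Why: Friedel–Crafts acylation of a phenol with a carboxylic acid and BF3 (Nencki type): C5' is the only free carbon of ring B and is activated by three oxygens, the one free carbon of ring A sits on a ring deactivated by its boron-bound acetyl group, and the acid medium leaves no O-acetates to remove and no phenoxide that could start a Smiles shift.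

Compound list
1 | methyl 3-oxopentanoate | CCC(=O)CC(=O)OC | starting material
2 | N-methoxy-N-methylacetamide | CC(=O)N(C)OC | starting material
3 | methyl 4-methyl-3,5-dioxohexanoate (racemic, labile C4) | CC(=O)C(C)C(=O)CC(=O)OC | intermediate
4 | 4-hydroxy-5,6-dimethyl-2H-pyran-2-one | CC1=C(C)C(O)=CC(=O)O1 | intermediate
5 | 4-methoxy-5,6-dimethyl-2H-pyran-2-one | CC1=C(C)C(OC)=CC(=O)O1 | intermediate
6 | 6-(bromomethyl)-4-methoxy-5-methyl-2H-pyran-2-one | COC1=CC(=O)OC(CBr)=C1C | intermediate
7 | 2,6-dimethoxytoluene | COc1cccc(OC)c1C | starting material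
8 | 2-(3,5-dimethoxy-4-methylphenyl)-4,4,5,5-tetramethyl-1,3,2-dioxaborolane | COc1cc(B2OC(C)(C)C(C)(C)O2)cc(OC)c1C | intermediate
9 | 3,5-dimethoxy-4-methylphenol | COc1cc(O)cc(OC)c1C | intermediate
10 | 2-iodo-3,5-dimethoxy-4-methylphenol | COc1cc(O)c(I)c(OC)c1C | intermediate
11 | tert-butyl(2-iodo-3,5-dimethoxy-4-methylphenoxy)dimethylsilane | COc1cc(O[Si](C)(C)C(C)(C)C)c(I)c(OC)c1C | intermediate
12 | tributyl(1-ethoxyethenyl)stannane | CCCC[Sn](CCCC)(CCCC)C(=C)OCC | starting material
13 | tert-butyl[2-(1-ethoxyethenyl)-3,5-dimethoxy-4-methylphenoxy]dimethylsilane | C=C(OCC)c1c(O[Si](C)(C)C(C)(C)C)cc(OC)c(C)c1OC | intermediate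
14 | caesium 2-(1-ethoxyethenyl)-3,5-dimethoxy-4-methylphenolate | [Cs+].[O-]c1cc(OC)c(C)c(OC)c1C(=C)OCC | intermediate
15 | 6-{[2-(1-ethoxyethenyl)-3,5-dimethoxy-4-methylphenoxy]methyl}-4-methoxy-5-methyl-2H-pyran-2-one | C=C(OCC)c1c(OCC2=C(C)C(OC)=CC(=O)O2)cc(OC)c(C)c1OC | intermediate
16 | methyl (2E)-6-[2-(1-ethoxyethenyl)-3,5-dimethoxy-4-methylphenoxy]-3-methoxy-4-methyl-5-oxohex-2-enoate (racemic, labile C4; present as magnesium enolate) | COC(=O)/C=C(/OC)C(C)C(=O)COc1cc(OC)c(C)c(OC)c1C(=C)OCC | intermediate
17 | 2-[2-(1-ethoxyethenyl)-3,5-dimethoxy-4-methylphenoxy]-5-methoxy-4-methylbenzene-1,3-diol | C=C(OCC)c1c(Oc2c(O)c(C)c(OC)cc2O)cc(OC)c(C)c1OC | intermediate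
18 | 1-[6-(2,6-dihydroxy-4-methoxy-3-methylphenoxy)-2,4-dimethoxy-3-methylphenyl]ethanone | COc1cc(Oc2c(O)c(C)c(OC)cc2O)c(C(C)=O)c(OC)c1C | intermediate
19 | 1-[6-(2,6-dihydroxy-4-methoxy-3-methylphenoxy)-2-hydroxy-4-methoxy-3-methylphenyl]ethanone | COc1cc(Oc2c(O)c(C)c(OC)cc2O)c(C(C)=O)c(O)c1C | intermediate
20 | leprolomin | COc1cc(Oc2c(O)c(C)c(OC)c(C(C)=O)c2O)c(C(C)=O)c(O)c1C | target

Total step count: 11. Longest linear sequence: 8 (steps 1–4 and 8–11). The ring A branch (steps 5–7) joins at step 8.

Steps most likely to fail

1. Step 9. The ring-opened ester may rest as the stabilised C4 anion, so the small share of the α-aryloxy enolate closes too slowly. The poorly electrophilic β-methoxy enoate may resist attack, and re-lactonisation on the quench would return the pyrone.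

The fallback builds the ether bond between two finished arenes by known chemistry. It sets out from 9 and from 8 (isolated instead of being oxidised) and comes back at 18.

- Ring B phenol, from 9:
  - Friedel–Crafts acetylation of 9 (AcOH, BF3·OEt2) would give 1-(6-hydroxy-2,4-dimethoxy-3-methylphenyl)ethanone F1.
  - AlCl3 in warm chlorobenzene would cleave the methoxy group next to the acetyl to give 1-(2,6-dihydroxy-4-methoxy-3-methylphenyl)ethanone F2.
  - BnBr with K2CO3 in DMF would give 1-[2,6-bis(benzyloxy)-4-methoxy-3-methylphenyl]ethanone F3.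
  - Baeyer–Villiger oxidation (mCPBA, CH2Cl2) would give 2,6-bis(benzyloxy)-4-methoxy-3-methylphenyl acetate F4.
  - Methanolysis (K2CO3, MeOH) would give 2,6-bis(benzyloxy)-4-methoxy-3-methylphenol F5, whose hydroxyl sits at the future C1'.
- Ring A bromide, from 8:
  - CuBr2 in aqueous methanol at 80 °C would convert 8 into 5-bromo-1,3-dimethoxy-2-methylbenzene F6.
  - AcCl with SnCl4 would give 1-(6-bromo-2,4-dimethoxy-3-methylphenyl)ethanone F7.
- Union and return:
  - Ullmann ether coupling of F5 with F7 (CuI, picolinic acid, K3PO4, DMSO, 90 °C), helped by the ortho acetyl of the bromide, would give 1-{6-[2,6-bis(benzyloxy)-4-methoxy-3-methylphenoxy]-2,4-dimethoxy-3-methylphenyl}ethanone F8.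
  - Hydrogenolysis (H2, palladium on carbon, EtOAc) returns to 18.

2. Step 7. Oxidative addition and transmetalation at the doubly ortho-substituted iodide may be slow, so protodeiodination takes over. The very electron-rich enol ether may also hydrolyse during isolation.

The fallback changes the latent acetyl to an alkyne. It sets out from 11 and comes back at 18.

- Sonogashira coupling of 11 with ethynyltrimethylsilane (PdCl2(PPh3)2, CuI, Et3N, THF, 50 °C), which brings in a slim, linear partner, would give tert-butyl{3,5-dimethoxy-4-methyl-2-[(trimethylsilyl)ethynyl]phenoxy}dimethylsilane F9.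
- CsF in moist DMF with 6 would remove both silyl groups and alkylate the phenoxide to give 6-[(2-ethynyl-3,5-dimethoxy-4-methylphenoxy)methyl]-4-methoxy-5-methyl-2H-pyran-2-one F10.
- The conditions of step 9 without the acid hydrolysis would give 2-(2-ethynyl-3,5-dimethoxy-4-methylphenoxy)-5-methoxy-4-methylbenzene-1,3-diol F11.
- Markovnikov hydration of this electron-rich arylalkyne (Ph3PAuNTf2 cat., dioxane–H2O, or TsOH·H2O in wet MeCN) returns to 18.

3. Step 4. Hydrogen abstraction from the C5 methyl, ionic bromination of the ring at C3, or a second bromination may erode site selectivity.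

The fallback lets acidity rather than radical stability choose the site. It sets out from 5 and comes back at 6.

- LiN(SiMe3)2 in THF at −78 °C removes a proton only from the C6 methyl, the one that is vinylogous to the lactone carbonyl, and would give lithium 4-methoxy-5-methyl-6-methylidene-6H-pyran-2-olate F12.
- Oxygen transfer from 2-(phenylsulfonyl)-3-phenyloxaziridine and an NH4Cl quench would give 6-(hydroxymethyl)-4-methoxy-5-methyl-2H-pyran-2-one F13.
- The Appel reaction (CBr4, PPh3, CH2Cl2, 0 °C) returns to 6.

Further compounds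
F1 | step 9 | 1-(6-hydroxy-2,4-dimethoxy-3-methylphenyl)ethanone | COc1cc(O)c(C(C)=O)c(OC)c1C
F2 | step 9 | 1-(2,6-dihydroxy-4-methoxy-3-methylphenyl)ethanone | COc1cc(O)c(C(C)=O)c(O)c1C
F3 | step 9 | 1-[2,6-bis(benzyloxy)-4-methoxy-3-methylphenyl]ethanone | COc1cc(OCc2ccccc2)c(C(C)=O)c(OCc2ccccc2)c1C
F4 | step 9 | 2,6-bis(benzyloxy)-4-methoxy-3-methylphenyl acetate | COc1cc(OCc2ccccc2)c(OC(C)=O)c(OCc2ccccc2)c1C
F5 | step 9 | 2,6-bis(benzyloxy)-4-methoxy-3-methylphenol | COc1cc(OCc2ccccc2)c(O)c(OCc2ccccc2)c1C
F6 | step 9 | 5-bromo-1,3-dimethoxy-2-methylbenzene | COc1cc(Br)cc(OC)c1C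
F7 | step 9 | 1-(6-bromo-2,4-dimethoxy-3-methylphenyl)ethanone | COc1cc(Br)c(C(C)=O)c(OC)c1C
F8 | step 9 | 1-{6-[2,6-bis(benzyloxy)-4-methoxy-3-methylphenoxy]-2,4-dimethoxy-3-methylphenyl}ethanone | COc1cc(Oc2c(OCc3ccccc3)c(C)c(OC)cc2OCc2ccccc2)c(C(C)=O)c(OC)c1C
F9 | step 7 | tert-butyl{3,5-dimethoxy-4-methyl-2-[(trimethylsilyl)ethynyl]phenoxy}dimethylsilane | COc1cc(O[Si](C)(C)C(C)(C)C)c(C#C[Si](C)(C)C)c(OC)c1C
F10 | step 7 | 6-[(2-ethynyl-3,5-dimethoxy-4-methylphenoxy)methyl]-4-methoxy-5-methyl-2H-pyran-2-one | C#Cc1c(OCC2=C(C)C(OC)=CC(=O)O2)cc(OC)c(C)c1OC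
F11 | step 7 | 2-(2-ethynyl-3,5-dimethoxy-4-methylphenoxy)-5-methoxy-4-methylbenzene-1,3-diol | C#Cc1c(Oc2c(O)c(C)c(OC)cc2O)cc(OC)c(C)c1OC
F12 | step 4 | lithium 4-methoxy-5-methyl-6-methylidene-6H-pyran-2-olate | [Li+].[O-]C1=CC(OC)=C(C)C(=C)O1
F13 | step 4 | 6-(hydroxymethyl)-4-methoxy-5-methyl-2H-pyran-2-one | COC1=CC(=O)OC(CO)=C1C
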